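The constants of the five candidate steps are hidden, so I keep a ledger of the electrophile from the readings themselves.

in all of them: electrophile 0.50 M

| charge | nucleophile | free base | remark | time |
|---|---|---|---|---|
| amber | 0.40 M | 0.35 M | run made earlier |  |
| red | 0.40 M | 0.54 M | run made earlier |  |
| winter | 0.400 M | 0.380 M |  | 1.5 h |
| autumn | 0.400 M | 0.250 M |  | 1.5 h |

- amber (time / min: electrophile / %, target / %): 8.00: 78.6, 16.3; 15.0: 67.1, 27.5; 40.0: 38.9, 36.0; 90.0: 18.9, 35.3
- red (time / min: electrophile / %, target / %): 8.00: 79.9, 18.1; 15.0: 64.2, 24.8; 40.0: 39.1, 35.8; 90.0: 17.3, 39.7

(each reading ± 1 percentage point)

- percent here means electrophile units held: one side product B counts as two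
- what was read earlier has a scatter of 1 percentage point, one standard deviation
- candidate steps: electrophile + nucleophile -> acid set free + target; nucleophile + acid set free <-> protonated nucleophile; acid set free + free base <-> salt of the base; electrophile + acid set free -> side product A; electrophile + target -> side product B

- part of the electrophile that has reacted at the end, winter
- part of the electrophile that has reacted at the end, autumn
- what raising the concentration of free base from its lowest to its highest value here does to the part of the electrophile that has reacted (changes below 5 percentage points count as none) (no change / it rises / it falls)

I book each reacted unit of electrophile as target or as side product B, which holds two units but took one pass through the first step; I book nothing under side product A, an assumption these readings do not test. The acid set free so far is then half the sum of reacted and target, times the electrophile charge. Averaging amber and red at their last reading, which falls at the asked 1.5 h, gives 81.9% reacted, of which 37.5% is target and 44.4% side product B, and so 0.298 M of acid: this is the acid tally, the acid released as counted from the electrophile ledger.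

The tally lies below amber's 0.35 M of free base, and amber and red read alike within the scatter, so for winter, whose 0.380 M also exceeds it, I commit to 81.9%.

Autumn's 0.250 M falls short of the tally by 0.0485 M, and the tally at 40.0 min already reads 0.242 M, near that charge. As a rough assumption of my own, I let the surplus fall on the nucleophile from that reading on, growing from nothing there to about half of the 0.102 M unreacted by the end, which makes a quarter on average over the stretch. The first step booked 11.2% of the charge in that stretch and runs in proportion to free nucleophile, so on this assumption I book a loss of 2.7 percentage points for autumn. Leaving the entry for side product B as it stands, I commit to 79.2%, a gap below 5 points, hence no change.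

The forecast gives 82%, 79% and no change, holding for the earlier runs that “base was never exhausted”.

The flask gives 81.7% for winter and 79.2% for autumn, a change of 2.5 points, so the answer is no change. Autumn's protonated nucleophile, however, stands at 0.0490 M after 0.750 h, which is 31.3% of the unconsumed nucleophile, a share my assumption does not reach so soon after its start, so the match of my autumn figure with the flask's is no proof of that assumption.

    electrophile + nucleophile → acid set free + target (k = 0.00133 M⁻¹ s⁻¹)
    nucleophile + acid set free ⇌ protonated nucleophile, settled at all times (K = 444 M⁻¹)
    acid set free + free base ⇌ salt of the base, settled at all times (K = 3300 M⁻¹)
    electrophile + acid set free → side product A (k = 9.00 × 10⁻⁴ M⁻¹ s⁻¹)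
    electrophile + target → side product B (k = 6.74 × 10⁻⁴ M⁻¹ s⁻¹)

At the end of winter the salt of the base, the protonated nucleophile and the free acid together hold 0.297 M, counted on the acid side, against my tally of 0.298 M, counted on the electrophile side. The neighbour flask, charged with 0.85 M of electrophile and otherwise like winter, has 70.0% reacted and 14.9% as target, so the same tally gives 0.361 M, just under its 0.380 M of free base. There the salt stands at 0.335 M, the protonated nucleophile at 0.0203 M, and the free nucleophile at 5.02% of its charge.

The runs are calculated with constants of no real substance.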